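**Strategy.** Everything rests on closing ring B (C4–C5–C6–C7–C8–C9; own locants, listed below) of the benzyl-bearing octalin last, by making the C4–C9 bond. A 6-exo Mizoroki–Heck cyclization of the ring A enol triflate (C4) onto a trisubstituted C9=C10 alkene, held in a C5 side chain that already carries the finished second octalin (rings C/D), forms ring B and quaternary C9 in one operation and leaves the C3=C4 alkene in place. It exploits that sp2 ring-fusion carbon C4 bears quaternary C9, whose C10–C11 bridge to quaternary C12 forces β-hydride elimination into one non-migrating C10=C11 alkene, hydrogenated afterwards.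

Key step: step 13

Locants used (own numbering):
- Ring A: C1 (CHMe), C2, C3 (=CH), C4 (=C, fusion), C5 (fusion CH), C22 (C(Me)CH2Ar).
- Ring B: C4, C5, C6, C7, C8, C9 (C(Me) carrying the bridge C10–C11).
- Ring C: C12 (C(Me)), C13, C18 (fusion CH), C19, C20, C21 (CHMe).
- Ring D: C13=C14, C15, C16, C17 (CMe2), C18.

Remark 1: the target is drawn as the free bis(hydrogen sulfate), so the last step ends with proton exchange of the pyridinium salt.

Remark 2: 13 is used as its (E) isomer, obtained by fractional distillation of the commercial E/Z mixture. The geometry of this alkene is erased in steps 13 and 14.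

**Ring A fragment**

Step 1
Reactants: 1 propanal; 2 methyl vinyl ketone
Product: 3 (R)-2-methyl-5-oxohexanal
Conditions: (S)-2-[methoxy(diphenyl)methyl]pyrrolidine (5 mol %), ethyl 3,4-dihydroxybenzoate (20 mol %), neat, 4 °C
Reagents that add atoms: none
Why: Enamine-catalysed Michael addition of the aldehyde to the enone, in which the (S)-diarylprolinol ether shields one enamine face so that the methyl-bearing centre (later C1) should form as R.

Step 2
Reactants: 3 (R)-2-methyl-5-oxohexanal
Product: 4 (R)-4-methylcyclohex-2-en-1-one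
Conditions: LiOH·H2O (cat.), i-PrOH, rt
Reagents that add atoms: none
Why: Intramolecular aldol condensation of the methyl ketone onto the aldehyde closes ring A as the enone without touching the γ-stereocentre.

Step 3
Reactants: 4 (R)-4-methylcyclohex-2-en-1-one; 5 2,5-dimethoxybenzyl chloride
Product: 7 {[(3S,4R)-3-(2,5-dimethoxybenzyl)-4-methylcyclohex-1-en-1-yl]oxy}trimethylsilane, via 2,5-dimethoxybenzylmagnesium chloride 6 (not isolated)
Conditions: 5, Mg, THF, 0 °C; then CuBr·SMe2 (10 mol %), TMSCl, 4, THF, −78 °C; Et3N quench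
Reagents that add atoms: chlorotrimethylsilane C[Si](C)(C)Cl
Why: Copper-catalysed 1,4-addition of the benzylic Grignard reagent, accelerated and trapped by TMSCl, places the arylmethyl group on the β-carbon trans to the methyl group (this centre is planarised again in step 4).

Step 4
Reactants: 7 silyl enol ether
Product: 8 (R)-3-(2,5-dimethoxybenzyl)-4-methylcyclohex-2-en-1-one
Conditions: Pd(OAc)2 (10 mol %), O2 (1 atm), DMSO, rt
Reagents that add atoms: none
Why: Saegusa–Ito oxidation (palladium enolate, β-hydride elimination) regenerates the enone with the benzyl group now on the β-carbon and leaves the γ-methyl stereocentre untouched.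

Step 5
Reactants: 8 (R)-3-(2,5-dimethoxybenzyl)-4-methylcyclohex-2-en-1-one
Product: 10 (2S,3R,4R)-2-allyl-3-(2,5-dimethoxybenzyl)-3,4-dimethylcyclohexan-1-one, via lithium enolate 9 (not isolated)
Conditions: Me2CuLi (from MeLi, CuI), Et2O, −20 °C; then allyl bromide, HMPA, THF, −20 °C → rt
Reagents that add atoms: lithium dimethylcuprate [Li+].C[Cu-]C; allyl bromide C=CCBr
Why: Cuprate 1,4-addition anti to the pseudoaxial γ-methyl sets quaternary C22 (methyl trans to C1-Me, benzyl cis), and the regiodefined enolate should be allylated at C5 by axial attack on the face opposite to the benzyl group, which is pseudoaxial in the enolate conformer with both methyls equatorial (tandem conjugate addition–enolate alkylation).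

**Rings C/D fragment**

Step 6
Reactants: 11 (S)-(−)-pulegone
Product: 12 (2R,3S)-2,3-dimethyl-6-(propan-2-ylidene)cyclohexan-1-one (trans-6-methylpulegone)
Conditions: LiN(i-Pr)2, THF, −78 °C; MeI, −78 → 0 °C
Reagents that add atoms: iodomethane CI
Why: Kinetic α′-deprotonation of the cross-conjugated enone and SN2 methylation (enolate alkylation) introduce the C12 methyl group, whose centre is planarised again in step 7.

Step 7
Reactants: 12 trans-6-methylpulegone; 13 (E)-1,3-dichlorobut-2-ene
Product: 14 (2R,3S)-2-[(E)-3-chlorobut-2-en-1-yl]-2,3-dimethyl-6-(propan-2-ylidene)cyclohexan-1-one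
Conditions: LiN(i-Pr)2, THF/DMPU, −78 → 0 °C; 13, NaI (cat.)
Reagents that add atoms: none
Why: Second α′-enolate alkylation at the allylic CH2Cl, in which A(1,2) strain makes the neighbouring C21 methyl pseudoaxial so that the electrophile should enter anti to it, setting quaternary C12 with the chain trans and the methyl cis to C21-Me.

Step 8
Reactants: 14 dienone; 15 2-(2-bromoethyl)-1,3-dioxolane
Product: 17 (2R,3S,6R)-2-[(E)-3-chlorobut-2-en-1-yl]-6-[4-(1,3-dioxolan-2-yl)-2-methylbutan-2-yl]-2,3-dimethylcyclohexan-1-one, via [2-(1,3-dioxolan-2-yl)ethyl]magnesium bromide 16 (not isolated)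
Conditions: 15, Mg, THF, 25 °C; then CuBr·SMe2 (10 mol %), 14, THF, −20 °C; NH4Cl work-up; then KOH (cat.), EtOH, reflux
Reagents that add atoms: none
Why: Copper-catalysed conjugate addition of the acetal Grignard reagent to the s-cis β,β-dimethyl enone builds the gem-dimethyl carbon C17, and base equilibration at C18 should place the bulky substituent equatorial, trans to the C21 methyl.

Step 9
Reactants: 17 keto acetal
Product: 18 4-{(1R,3R,4S)-3-[(E)-3-chlorobut-2-en-1-yl]-3,4-dimethyl-2-oxocyclohexyl}-4-methylpentanal
Conditions: 1 M HCl, THF, rt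
Reagents that add atoms: water O
Why: Mild acidic acetal hydrolysis frees the C14 aldehyde while the vinyl chloride and the hindered ketone are inert.

Step 10
Reactants: 18 keto aldehyde
Product: 19 (1R,2S,4aR)-1-[(E)-3-chlorobut-2-en-1-yl]-1,2,5,5-tetramethyl-1,2,3,4,4a,5,6,7-octahydronaphthalene
Conditions: TiCl3(DME)1.5, Zn–Cu couple, DME, reflux, slow addition (high dilution)
Reagents that add atoms: none
Why: Intramolecular McMurry coupling of the C13 ketone with the C14 aldehyde on low-valent titanium closes ring D and puts the C13=C14 alkene directly in its final position, with alkenes and vinyl chlorides tolerated and no stereocentre touched.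

**Union, ring B closure and endgame**

Step 11
Reactants: 10 ring A allyl ketone; 19 rings C/D vinyl chloride
Product: 21 (2S,3R,4R)-3-(2,5-dimethoxybenzyl)-3,4-dimethyl-2-{(E)-4-methyl-6-[(1R,2S,4aR)-1,2,5,5-tetramethyl-1,2,3,4,4a,5,6,7-octahydronaphthalen-1-yl]hex-4-en-1-yl}cyclohexan-1-one, via B-alkyl-9-BBN borane 20 (not isolated)
Conditions: 9-BBN, THF, 0 °C → rt; then 19, Pd(OAc)2 (5 mol %), SPhos (10 mol %), K3PO4 (aq.), THF, 45 °C
Reagents that add atoms: none
Why: Anti-Markovnikov hydroboration of the terminal alkene is faster than reduction of the hindered ketone, and B-alkyl Suzuki–Miyaura coupling with the alkenyl chloride forms C8–C9 with retention of alkene geometry.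

Step 12
Reactants: 21 coupled ketone
Product: 22 ring A enol triflate of 21 (C3=C4 double bond, OTf on C4)
Conditions: KN(SiMe3)2, THF, −78 °C; PhNTf2
Reagents that add atoms: N-phenylbis(trifluoromethanesulfonimide) O=S(=O)(N(c1ccccc1)S(=O)(=O)C(F)(F)F)C(F)(F)F
Why: Kinetic deprotonation at the less hindered C3 methylene and O-triflation give the C3=C4 enol triflate regioselectively and lock the C5 stereocentre.

Step 13
Reactants: 22 enol triflate
Product: 23 ring-B-closed tetracycle with an (E)-C10=C11 alkene between the two octalins (dimethyl ether)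
Conditions: Pd(OAc)2 (10 mol %), PPh3 (25 mol %), Et3N, MeCN, 80 °C
Reagents that add atoms: none
Why: Oxidative addition of zerovalent palladium into the C4–O bond gives a cationic vinylpalladium species; syn-carbopalladation of the tethered alkene (6-exo-trig, C4–C9 bond) closes ring B, and β-hydride elimination toward C11, the only β-hydrogens available, releases the (E)-C10=C11 alkene, which cannot migrate because it lies between quaternary C9 and C12. The closest known reaction type is the intramolecular Mizoroki–Heck cyclization of cyclohexenyl triflates onto trisubstituted alkenes to form all-carbon quaternary centres. The new stereocentre C9 is controlled by C5: the three-carbon tether leaves C5 on the face opposite to H5, so C9 can reach only that π-face of C4, and because the palladium-bearing carbon C10 must eclipse the C4–Pd bond it ends up axial on the H5 side with the methyl equatorial, that is, bridge cis to H5 as required, whatever the E/Z geometry of the alkene. The step needs 6-exo over 7-endo closure and insertion faster than triflate reduction; the chair-like six-membered transition state, the cationic triflate pathway and the inertness of the hindered C13=C14 alkene and the arene should secure this.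

Step 14
Reactants: 23 Heck product
Product: 24 dimethyl ether of the desulfated target
Conditions: H2 (1 atm), PtO2 (cat.), EtOAc, rt, stopped after one equivalent
Reagents that add atoms: none
Why: Chemoselective heterogeneous hydrogenation saturates the only disubstituted alkene (C10=C11), while the two trisubstituted ring alkenes, each flanked by a quaternary carbon, should react far more slowly.

Step 15
Reactants: 24 dimethyl ether
Product: 25 quinone (2-substituted 1,4-benzoquinone)
Conditions: (NH4)2Ce(NO3)6, MeCN/H2O, 0 °C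
Reagents that add atoms: water O
Why: Oxidative demethylation of the p-dimethoxyarene by the one-electron oxidant gives the benzoquinone, a reaction that tolerates isolated trisubstituted alkenes.

Step 16
Reactants: 25 quinone
Product: 26 hydroquinone (desulfated target)
Conditions: Na2S2O4, THF/H2O, rt
Reagents that add atoms: none
Why: Dithionite reduction of the quinone gives the hydroquinone under neutral conditions.

Step 17
Reactants: 26 hydroquinone
Product: 27 target
Conditions: SO3·pyridine, pyridine, 50 °C; then sulfonic acid resin (H+ form), MeOH/H2O, 0 °C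
Reagents that add atoms: sulfur trioxide–pyridine complex O=S(=O)([O-])[n+]1ccccc1
Why: O-Sulfation of both phenols with the SO3·pyridine complex, followed by proton exchange, gives the bis(hydrogen sulfate) without acid strong enough to isomerise the alkenes.

**Compound list**

1 | propanal | CCC=O | starting material
2 | methyl vinyl ketone | CC(=O)C=C | starting material
3 | (R)-2-methyl-5-oxohexanal | C[C@@H](C=O)CCC(C)=O | intermediate
4 | (R)-4-methylcyclohex-2-en-1-one | C[C@@H]1CCC(=O)C=C1 | intermediate
5 | 2,5-dimethoxybenzyl chloride | COc1ccc(OC)c(CCl)c1 | starting material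
6 | 2,5-dimethoxybenzylmagnesium chloride | COc1ccc(OC)c(C[Mg]Cl)c1 | intermediate (not isolated)
7 | {[(3S,4R)-3-(2,5-dimethoxybenzyl)-4-methylcyclohex-1-en-1-yl]oxy}trimethylsilane (benzyl trans to methyl) | C[C@@H]1CCC(O[Si](C)(C)C)=C[C@H]1Cc1cc(OC)ccc1OC | intermediate
8 | (R)-3-(2,5-dimethoxybenzyl)-4-methylcyclohex-2-en-1-one | C[C@@H]1CCC(=O)C=C1Cc1cc(OC)ccc1OC | intermediate
9 | lithium enolate of (4R)-3-(2,5-dimethoxybenzyl)-3,4-dimethylcyclohexanone (methyls trans; C4–O, C4=C5) | C[C@@H]1CCC(O[Li])=C[C@]1(C)Cc1cc(OC)ccc1OC | intermediate (not isolated)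
10 | (2S,3R,4R)-2-allyl-3-(2,5-dimethoxybenzyl)-3,4-dimethylcyclohexan-1-one (allyl trans to benzyl, benzyl cis to C4-methyl) | C[C@@H]1CCC(=O)[C@@H](CC=C)[C@]1(C)Cc1cc(OC)ccc1OC | intermediate
11 | (S)-(−)-pulegone | C[C@H]1CCC(=C(C)C)C(=O)C1 | starting material
12 | (2R,3S)-2,3-dimethyl-6-(propan-2-ylidene)cyclohexan-1-one | C[C@H]1C(=O)C(=C(C)C)CC[C@@H]1C | intermediate
13 | (E)-1,3-dichlorobut-2-ene | C/C(Cl)=C\CCl | starting material
14 | (2R,3S)-2-[(E)-3-chlorobut-2-en-1-yl]-2,3-dimethyl-6-(propan-2-ylidene)cyclohexan-1-one | C/C(Cl)=C\C[C@@]1(C)C(=O)C(=C(C)C)CC[C@@H]1C | intermediate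
15 | 2-(2-bromoethyl)-1,3-dioxolane | BrCCC1OCCO1 | starting material
16 | [2-(1,3-dioxolan-2-yl)ethyl]magnesium bromide | Br[Mg]CCC1OCCO1 | intermediate (not isolated)
17 | (2R,3S,6R)-2-[(E)-3-chlorobut-2-en-1-yl]-6-[4-(1,3-dioxolan-2-yl)-2-methylbutan-2-yl]-2,3-dimethylcyclohexan-1-one | C/C(Cl)=C\C[C@@]1(C)C(=O)[C@@H](C(C)(C)CCC2OCCO2)CC[C@@H]1C | intermediate
18 | 4-{(1R,3R,4S)-3-[(E)-3-chlorobut-2-en-1-yl]-3,4-dimethyl-2-oxocyclohexyl}-4-methylpentanal | C/C(Cl)=C\C[C@@]1(C)C(=O)[C@@H](C(C)(C)CCC=O)CC[C@@H]1C | intermediate
19 | (1R,2S,4aR)-1-[(E)-3-chlorobut-2-en-1-yl]-1,2,5,5-tetramethyl-1,2,3,4,4a,5,6,7-octahydronaphthalene | C/C(Cl)=C\C[C@@]1(C)C2=CCCC(C)(C)[C@H]2CC[C@@H]1C | intermediate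
20 | B-alkyl-9-BBN borane from 10 (9-BBN on the terminal carbon C8 of the former allyl group) | C[C@@H]1CCC(=O)[C@@H](CCCB2C3CCCC2CCC3)[C@]1(C)Cc1cc(OC)ccc1OC | intermediate (not isolated)
21 | (2S,3R,4R)-3-(2,5-dimethoxybenzyl)-3,4-dimethyl-2-{(E)-4-methyl-6-[(1R,2S,4aR)-1,2,5,5-tetramethyl-1,2,3,4,4a,5,6,7-octahydronaphthalen-1-yl]hex-4-en-1-yl}cyclohexan-1-one | C[C@@H]1CCC(=O)[C@@H](CCC/C(C)=C/C[C@@]2(C)C3=CCCC(C)(C)[C@H]3CC[C@@H]2C)[C@]1(C)Cc1cc(OC)ccc1OC | intermediate
22 | enol triflate of 21 (ring A cyclohex-1-enyl triflate, C3=C4, configuration at C5, C22, C1 as in 21) | C[C@@H]1CC=C(OS(=O)(=O)C(F)(F)F)[C@@H](CCC/C(C)=C/C[C@@]2(C)C3=CCCC(C)(C)[C@H]3CC[C@@H]2C)[C@]1(C)Cc1cc(OC)ccc1OC | intermediate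
23 | 10,11-didehydro derivative of the desulfated target's dimethyl ether ((E)-CH=CH bridge; C9 bridge cis to H5, C9 methyl trans) | C[C@@H]1CC=C2[C@@H](CCC[C@@]2(C)/C=C/[C@@]2(C)C3=CCCC(C)(C)[C@H]3CC[C@@H]2C)[C@]1(C)Cc1cc(OC)ccc1OC | intermediate
24 | dimethyl ether of the desulfated target | C[C@@H]1CC=C2[C@@H](CCC[C@@]2(C)CC[C@@]2(C)C3=CCCC(C)(C)[C@H]3CC[C@@H]2C)[C@]1(C)Cc1cc(OC)ccc1OC | intermediate
25 | quinone (2-substituted 1,4-benzoquinone) | C[C@@H]1CC=C2[C@@H](CCC[C@@]2(C)CC[C@@]2(C)C3=CCCC(C)(C)[C@H]3CC[C@@H]2C)[C@]1(C)CC1=CC(=O)C=CC1=O | intermediate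
26 | hydroquinone of the target (free 1,4-diol) | C[C@@H]1CC=C2[C@@H](CCC[C@@]2(C)CC[C@@]2(C)C3=CCCC(C)(C)[C@H]3CC[C@@H]2C)[C@]1(C)Cc1cc(O)ccc1O | intermediate
27 | target (bis(hydrogen sulfate)) | C[C@@H]1CC=C2[C@@H](CCC[C@@]2(C)CC[C@@]2(C)C3=CCCC(C)(C)[C@H]3CC[C@@H]2C)[C@]1(C)Cc1cc(OS(=O)(=O)O)ccc1OS(=O)(=O)O | target

**Step count.** Total: 17 steps. Longest linear sequence: 12 steps (steps 1–5 and 11–17; the branch of steps 6–10 followed by 11–17 is equally long).

**Steps most likely to fail, with fallbacks**

Step 13. Carbopalladation of the hindered trisubstituted alkene may be outrun by reduction or hydrolysis of the triflate, or closure may occur in the 7-endo sense. The fallback closes ring B with a vinyl radical instead of a vinylpalladium species and sets out from ketone 21. Hydrazine hydrate (Et3N, EtOH, reflux) gives the hydrazone F1. Iodine and tetramethylguanidine (THF, 0 °C, Barton vinyl iodide synthesis) convert it into the less substituted vinyl iodide F2. Slow addition of Bu3SnH and AIBN (benzene, 80 °C) should then bring about 6-exo attack of the C4 vinyl radical on C9 from the tether face, followed by hydrogen transfer to C10. This comes back to the route at 24 without the hydrogenation step; the configuration at C9 would have to be confirmed at that stage.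

Step 7. Deprotonation of 12 may occur at the γ-methyl groups of the isopropylidene unit instead of at the hindered α′-methine, or the second alkylation may show poor facial selectivity. The fallback builds the quaternary centre on the saturated ketone and sets out from pulegone 11. Copper-catalysed conjugate addition of Grignard reagent 16 (CuBr·SMe2, THF, −20 °C; then KOH, EtOH) gives the 8-substituted menthone F3, which has only one enolisable methylene. LiN(i-Pr)2 and MeI give the 2-methyl ketone F4, and LiN(i-Pr)2 with 13 then gives 17, where the fallback rejoins the route. If the bulky C18 substituent reverses the facial preference, the two electrophiles are introduced in the opposite order.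

Step 10. Deoxygenation on the titanium surface may stop at the pinacolate of the very hindered ketone, or aldolisation of the keto aldehyde may compete. The fallback separates C–C bond formation from deoxygenation and sets out from 18. SmI2 (t-BuOH, THF, −78 °C) should give the cis-diol F5 by ketyl addition of the aldehyde to the ketone. Thiocarbonyldiimidazole (DMAP, toluene, reflux) gives the cyclic thionocarbonate F6. Heating in P(OMe)3 (110 °C, Corey–Winter olefination) gives 19, where the fallback rejoins the route.

**Further compounds**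

F1 | step 13 | hydrazone of ketone 21 | C[C@@H]1CCC(=NN)[C@@H](CCC/C(C)=C/C[C@@]2(C)C3=CCCC(C)(C)[C@H]3CC[C@@H]2C)[C@]1(C)Cc1cc(OC)ccc1OC
F2 | step 13 | ring A vinyl iodide (C3=C4, iodine on C4) corresponding to 22 | C[C@@H]1CC=C(I)[C@@H](CCC/C(C)=C/C[C@@]2(C)C3=CCCC(C)(C)[C@H]3CC[C@@H]2C)[C@]1(C)Cc1cc(OC)ccc1OC
F3 | step 7 | (2R,5S)-2-[4-(1,3-dioxolan-2-yl)-2-methylbutan-2-yl]-5-methylcyclohexan-1-one (trans) | C1C(=O)[C@@H](C(C)(C)CCC2OCCO2)CC[C@@H]1C
F4 | step 7 | 2-methyl derivative of F3 (methyl on C12, trans to the C21 methyl) | C[C@H]1C(=O)[C@@H](C(C)(C)CCC2OCCO2)CC[C@@H]1C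
F5 | step 10 | cis-13,14-diol of the rings C/D bicycle (the two carbinol centres are removed again and are left undefined) | C/C(Cl)=C\C[C@@]1(C)C2(O)C(O)CCC(C)(C)[C@H]2CC[C@@H]1C
F6 | step 10 | cyclic thionocarbonate of F5 | C/C(Cl)=C\C[C@@]1(C)C23OC(=S)OC2CCC(C)(C)[C@H]3CC[C@@H]1C
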